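**Retrosynthetic overview** (elemane numbering: ring C5–C10; C1=C2 vinyl and C14 methyl on C10; C3/C4/C15 on C5; C11–C13 on C7)
1. Enabling feature: C8(–O), C9H2, quaternary C10 and its vinyl group C1=C2 form a γ,δ-unsaturated-ketone (Claisen) retron once C8 is taken to the ketone level.
2. Key disconnection: cut C9–C10 and join C2 to the C8 oxygen. This gives an eight-membered 2-methylidene-oxocene (ring O, C2, C1, C10, C5, C6, C7, C8; exocyclic C9) from lactone 25; a [3,3] shift contracts it by two atoms to the cyclohexane.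
3. Lactone 25 comes from Shiina lactonisation of a seco acid. Its C5/C6 pair is set by an Evans syn-aldol of a (Z)-β,γ-unsaturated imide (C10 unit from prenol); the C3/C4/C15 unit is grown from the aldol acyl carbon.
4. After contraction, a C6–O-tethered bromoacetal radical cyclisation with oxygen capture sets C7 and C8. The (S)-acyl group comes from Roche ester; the acetal is then unmasked, methylenated and oxidised to the acrylic acid.
5. Ring order: eight-membered lactone (step 12), then cyclohexane by ring contraction (step 14), then a temporary cis-fused tetrahydrofuran acetal (step 19) that is opened in step 25.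

Key step: step 14

Assumption: the acetal carbon made in step 18 (later the lactol carbon) is carried as an epimer mixture and drawn without configuration, since it ends as the carboxyl carbon C12; aldehyde 12 and the stannane of step 7 are taken as purchasable.

**Step 1**
Reactants: 1 3-methylbut-2-en-1-ol (prenol)
Product: 4 4-methyl-3,6-dihydro-2H-pyran-2-one, via dilithiated prenol 2 (not isolated), via (Z)-5-hydroxy-3-methylpent-3-enoic acid 3 (not isolated)
Conditions: n-BuLi (2.2 equiv), TMEDA, Et2O/hexane, 0 °C to rt; CO2, −78 °C; 2 M HCl, rt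
Reagents that add atoms: carbon dioxide, O=C=O
Why: Alkoxide-directed allylic lithiation removes a proton from the methyl group cis to CH2OLi, so carboxylation of the dianion should give the (Z)-hydroxy acid, which lactonises on acidification and fixes the Z geometry of the future C1=C10 alkene.

**Step 2**
Reactants: 4 4-methyl-3,6-dihydro-2H-pyran-2-one
Product: 7 (Z)-5-[(tert-butyldimethylsilyl)oxy]-3-methylpent-3-enoic acid, via sodium (Z)-5-hydroxy-3-methylpent-3-enoate 5 (not isolated), via bis-silylated hydroxy acid 6 (not isolated)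
Conditions: NaOH (1.0 equiv), THF/H2O, 0 °C, evaporate; TBSCl (2.3 equiv), imidazole, DMF, rt; K2CO3 (cat.), MeOH/H2O; citric acid work-up
Reagents that add atoms: sodium hydroxide, [Na+].[OH-]; tert-butyldimethylsilyl chloride, CC(C)(C)[Si](C)(C)Cl
Why: Saponification, exhaustive silylation and selective cleavage of the labile silyl ester is the standard route to an O-silylated hydroxy acid, and the non-conjugated carboxylate should not isomerise under these mild bases.

**Step 3**
Reactants: 7 (Z)-5-[(tert-butyldimethylsilyl)oxy]-3-methylpent-3-enoic acid; 8 (S)-4-benzyl-1,3-oxazolidin-2-one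
Product: 11 (S)-4-benzyl-3-[(Z)-5-(tert-butyldimethylsilyloxy)-3-methylpent-3-enoyl]oxazolidin-2-one, via mixed pivalic anhydride 9 (not isolated), via lithiated oxazolidinone 10 (not isolated)
Conditions: PivCl, Et3N, THF, −78 to 0 °C; then 10 (from 8, n-BuLi, THF, −78 °C), −78 to 0 °C; NH4Cl
Reagents that add atoms: none
Why: N-Acylation of the lithiated Evans auxiliary with a mixed pivalic anhydride is the standard, non-isomerising way to attach a β,γ-unsaturated acid.

**Step 4**
Reactants: 11 (S)-4-benzyl-3-[(Z)-5-(tert-butyldimethylsilyloxy)-3-methylpent-3-enoyl]oxazolidin-2-one; 12 3-[(4-methoxybenzyl)oxy]propanal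
Product: 14 syn-aldol adduct (S)-4-benzyl-3-[(2S,3R)-3-hydroxy-5-(4-methoxybenzyloxy)-2-{(Z)-4-(tert-butyldimethylsilyloxy)but-2-en-2-yl}pentanoyl]oxazolidin-2-one, via Z-boron dienolate 13 (not isolated)
Conditions: Bu2BOTf, Et3N, CH2Cl2, −78 to 0 °C; 12, −78 to 0 °C; pH 7 buffer, MeOH, H2O2
Reagents that add atoms: none
Why: Evans boron aldol reaction, in which the Z(O)-dienolate reacts at its α-carbon through a Zimmerman–Traxler chair on the face away from the benzyl group, should set C5 and C6 (syn, 2S,3R) and leave the (Z)-trisubstituted alkene untouched.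

**Step 5**
Reactants: 14 syn-aldol adduct
Product: 15 Weinreb amide (2S,3R)-3-hydroxy-N-methoxy-N-methyl-5-(4-methoxybenzyloxy)-2-[(Z)-4-(tert-butyldimethylsilyloxy)but-2-en-2-yl]pentanamide
Conditions: Me3Al, MeONHMe·HCl, CH2Cl2, −20 to 0 °C; Rochelle salt
Reagents that add atoms: N,O-dimethylhydroxylamine hydrochloride, CNOC.Cl
Why: Aluminium-amide transamination of Evans syn-aldol imides with a free β-hydroxyl is standard and releases the auxiliary without epimerising C5.

**Step 6**
Reactants: 15 Weinreb amide
Product: 16 C6 TBS ether of Weinreb amide 15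
Conditions: TBSOTf, 2,6-lutidine, CH2Cl2, −78 to 0 °C
Reagents that add atoms: tert-butyldimethylsilyl triflate, CC(C)(C)[Si](C)(C)OS(=O)(=O)C(F)(F)F
Why: Silyl triflate silylation protects the secondary C6 hydroxyl, which later steers the ring contraction as an exo substituent.

**Step 7**
Reactants: 16 C6 TBS ether of Weinreb amide 15
Product: 18 ketone (3S,4R)-4-(tert-butyldimethylsilyloxy)-1-(methoxymethoxy)-6-(4-methoxybenzyloxy)-3-[(Z)-4-(tert-butyldimethylsilyloxy)but-2-en-2-yl]hexan-2-one, via lithium hemiaminal chelate 17 (not isolated)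
Conditions: Bu3SnCH2OMOM, n-BuLi, THF, −78 °C; then 16, −78 °C; NH4Cl
Reagents that add atoms: tributyl[(methoxymethoxy)methyl]stannane, CCCC[Sn](CCCC)(CCCC)COCOC
Why: Tin–lithium exchange gives (methoxymethoxy)methyllithium, which adds once to the Weinreb amide through a stable chelated tetrahedral intermediate and so places C15 with its oxygen on the former acyl carbon C4.

**Step 8**
Reactants: 18 ketone
Product: 19 methylidene compound (C4=C3H2 in place of the C4 carbonyl of 18)
Conditions: Cp2TiMe2, toluene/THF, 65 °C, dark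
Reagents that add atoms: dimethyltitanocene, [CH3-].[CH3-].[Ti+4].c1cc[cH-]c1.c1cc[cH-]c1
Why: Petasis methylenation is non-basic, so the epimerisable doubly activated C5 centre next to the ketone should survive while C3 is introduced.

**Step 9**
Reactants: 19 methylidene compound
Product: 20 primary alcohol (free C8 hydroxyl)
Conditions: DDQ, CH2Cl2/pH 7 buffer, 0 °C
Reagents that add atoms: none
Why: Oxidative PMB cleavage with DDQ is selective for the electron-rich benzyl ether and should spare silyl ethers, the MOM ether and the alkenes.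

**Step 10**
Reactants: 20 primary alcohol
Product: 22 C8 carboxylic acid, via aldehyde 21 (not isolated)
Conditions: TEMPO (cat.), PhI(OAc)2, MeCN/H2O, rt
Reagents that add atoms: water, O
Why: TEMPO/PhI(OAc)2 in aqueous acetonitrile oxidises a primary alcohol through the aldehyde hydrate to the acid without touching alkenes or silyl ethers.

**Step 11**
Reactants: 22 C8 carboxylic acid
Product: 23 seco acid (free C2 allylic hydroxyl)
Conditions: HF·pyridine, pyridine, THF, 0 °C
Reagents that add atoms: none
Why: Buffered HF·pyridine should remove the primary allylic TBS ether much faster than the hindered secondary C6 TBS ether.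

**Step 12**
Reactants: 23 seco acid
Product: 25 lactone (4R,5R,Z)-4-(tert-butyldimethylsilyloxy)-5-[3-(methoxymethoxy)prop-1-en-2-yl]-6-methyl-3,4,5,8-tetrahydro-2H-oxocin-2-one, via mixed nitrobenzoic anhydride 24 (not isolated)
Conditions: MNBA, DMAP (cat.), Et3N, CH2Cl2 (2 mM), rt, slow addition
Reagents that add atoms: none
Why: Shiina lactonisation under high dilution is a proven method for eight-membered lactones (8-exo-trig acyl substitution), and the Z-alkene holds the two termini cis and removes transannular hydrogens.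

**Step 13**
Reactants: 25 eight-membered lactone
Product: 26 enol ether (4R,5R,Z)-4-(tert-butyldimethylsilyloxy)-5-[3-(methoxymethoxy)prop-1-en-2-yl]-6-methyl-2-methylidene-3,4,5,8-tetrahydro-2H-oxocine
Conditions: Cp2TiMe2, toluene, 65 °C, dark; filtration through basic alumina
Reagents that add atoms: dimethyltitanocene, [CH3-].[CH3-].[Ti+4].c1cc[cH-]c1.c1cc[cH-]c1
Why: Petasis methylenation converts lactones into exocyclic enol ethers and so introduces C9 and completes the cyclic allyl vinyl ether.

**Step 14**
Reactants: 26 2-methylidene-oxocene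
Product: 27 ketone (3S,4R,5R)-5-(tert-butyldimethylsilyloxy)-3-ethenyl-4-[3-(methoxymethoxy)prop-1-en-2-yl]-3-methylcyclohexan-1-one
Conditions: toluene (0.01 M), BHT (cat.), base-washed sealed tube, 130 °C
Reagents that add atoms: none
Why: The allyl vinyl ether C9H2=C8–O–C2–C1=C10 built into the oxocene should undergo a concerted thermal [3,3]-sigmatropic (Claisen) shift in which C2–O breaks as C9–C10 forms, so O, C2 and C1 leave the ring (O as the C8 carbonyl oxygen, C1=C2 as the vinyl group) and the eight-membered ring contracts by two atoms to the cyclohexanone. The closest known reaction type is the Claisen ring contraction of methylenated unsaturated lactones with an endocyclic allylic C–O bond, the counterpart of the methylenation–Claisen ring expansion of vinyl lactones. The six-membered ring (C8, C9, C10, C5, C6, C7) closes by transannular, suprafacial attack of the exocyclic enol carbon C9 on C10 (formally 6-(enolendo)-exo-trig) through a bicyclo[3.3.1]-like chair–chair array in which the departing O–C2–C1 unit bridges one face of the new ring. The only new stereocentre, quaternary C10, is controlled by the C6 silyloxy group together with the C5 side chain: the bridge can only span the face opposite to both, because on the other face the C6–OTBS group would be forced endo against C2 or the C5 substituent would eclipse C1, so the vinyl group should end trans and the C14 methyl cis to the C6 oxygen and to C4. The step needs this facial selectivity and a clean pericyclic course, which are secured by the cis C5/C6 relationship from the aldol step, by the absence of any other 1,5-diene in 26, and by neutral, base-washed, non-polar conditions that suppress ionisation of the enol ether.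

**Step 15**
Reactants: 27 cyclohexanone
Product: 29 enol triflate (C7=C8–OTf) of ketone 27, via lithium enolate 28 (not isolated)
Conditions: LiHMDS, THF, −78 °C; PhNTf2, −78 to 0 °C; NH4Cl
Reagents that add atoms: N-phenylbis(trifluoromethanesulfonimide), O=S(=O)(N(c1ccccc1)S(=O)(=O)C(F)(F)F)C(F)(F)F
Why: Kinetic deprotonation should occur at C7 because C9 is neopentyl next to quaternary C10, the β-silyloxy group is not expelled at −78 °C, and O-triflation of the enolate is standard.

**Step 16**
Reactants: 29 enol triflate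
Product: 30 cyclohexene (C7=C8) with allylic C6 silyl ether
Conditions: Pd(OAc)2 (cat.), PPh3, Bu3N, HCO2H, DMF, 60 °C
Reagents that add atoms: none
Why: Palladium-catalysed formate reduction of an enol triflate gives the alkene regiospecifically and tolerates the other alkenes.

**Step 17**
Reactants: 30 cyclohexene silyl ether
Product: 31 allylic alcohol (free C6 hydroxyl)
Conditions: TBAF, THF, rt to 40 °C
Reagents that add atoms: none
Why: Fluoride cleaves the TBS ether while the MOM ether is inert.

**Step 18**
Reactants: 31 allylic alcohol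
Product: 32 bromoacetal (2-bromo-1-ethoxyethyl ether of 31; acetal epimers)
Conditions: ethyl vinyl ether, NBS, CH2Cl2, −40 to 0 °C
Reagents that add atoms: ethyl vinyl ether, C=COCC; N-bromosuccinimide, O=C1CCC(=O)N1Br
Why: Ueno–Stork haloacetalisation, in which the enol ether is by far the most nucleophilic alkene toward bromonium transfer and the C6 hydroxyl captures the oxocarbenium ion.

**Step 19**
Reactants: 32 bromoacetal
Product: 34 cis-fused bicyclic ethyl acetal with C8 α-hydroxyl, via C8 hydroperoxide 33 (not isolated)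
Conditions: Bu3SnH (slow addition), dry air, toluene, rt; then PPh3
Reagents that add atoms: dioxygen, O=O
Why: Oxygenative Ueno–Stork radical cyclisation, in which the tethered primary radical closes 5-exo-trig onto C7 from the face of the C6 oxygen (cis fusion sets C7) and the C8 radical is trapped by O2 on the α face, anti to the new ring and to the axial C14 methyl, which should set C8 trans to C7–C11.

**Step 20**
Reactants: 35 methyl (S)-3-hydroxy-2-methylpropanoate (Roche ester)
Product: 36 methyl (S)-3-(methoxymethoxy)-2-methylpropanoate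
Conditions: MOMCl, i-Pr2NEt, CH2Cl2, 0 °C to rt
Reagents that add atoms: chloromethyl methyl ether, COCCl
Why: Standard MOM protection that does not involve the stereocentre.

**Step 21**
Reactants: 36 methyl (S)-3-(methoxymethoxy)-2-methylpropanoate
Product: 37 (S)-3-(methoxymethoxy)-2-methylpropanoic acid
Conditions: LiOH, THF/H2O, 0 °C; 1 M HCl to pH 3
Reagents that add atoms: lithium hydroxide, [Li+].[OH-]
Why: Mild saponification at 0 °C should avoid epimerisation and β-elimination.

**Step 22**
Reactants: 34 bicyclic acetal alcohol; 37 (S)-3-(methoxymethoxy)-2-methylpropanoic acid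
Product: 39 C8 ester of 34 with acid 37, via Yamaguchi mixed anhydride 38 (not isolated)
Conditions: 2,4,6-trichlorobenzoyl chloride, Et3N, THF, rt; then 34, DMAP, toluene, rt
Reagents that add atoms: none
Why: Yamaguchi esterification acylates the only free hydroxyl (equatorial C8–OH) with retention at C8 and should not epimerise the α-stereocentre of the acid.

**Step 23**
Reactants: 39 C8 ester
Product: 41 lactol with free C15 and side-chain hydroxyls, via bromo acetal bis(borinate) 40 (not isolated)
Conditions: Me2BBr, CH2Cl2, −78 °C; then THF/sat. aq. NaHCO3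
Reagents that add atoms: water, O
Why: Dimethylboron bromide cleaves MOM ethers and tetrahydrofuranyl acetals at −78 °C without touching esters or alkenes, so one operation should free both primary hydroxyls and turn the ethyl acetal into the lactol.

**Step 24**
Reactants: 41 lactol
Product: 42 α-methylidene lactol
Conditions: aq. CH2O, pyrrolidine (cat.), propionic acid (cat.), i-PrOH, 45 °C
Reagents that add atoms: formaldehyde, C=O
Why: Organocatalytic Mannich–elimination α-methylenation of aldehydes acts on the open hydroxy-aldehyde form of the lactol and installs C13 under nearly neutral conditions.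

**Step 25**
Reactants: 42 α-methylidene lactol
Product: 43 target, 2-[(1S,2S,3R,4S,6S)-4-ethenyl-2-hydroxy-6-{[(2S)-3-hydroxy-2-methylpropanoyl]oxy}-3-(3-hydroxyprop-1-en-2-yl)-4-methylcyclohexyl]prop-2-enoic acid
Conditions: NaClO2, NaH2PO4, 2-methyl-2-butene, t-BuOH/H2O, 0 °C to rt; work-up at pH 5
Reagents that add atoms: sodium chlorite, [Na+].[O-]Cl=O
Why: Pinnick oxidation converts the enal tautomer of the α-methylidene lactol into the acrylic acid and thereby releases the C6 hydroxyl, while the chlorine scavenger protects the allylic alcohols and alkenes.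

**Compound list**
1 | 3-methylbut-2-en-1-ol (prenol) | CC(C)=CCO | starting material
2 | lithium (Z)-4-lithio-3-methylbut-2-en-1-olate | [Li]OC/C=C(C)\C[Li] | intermediate
3 | (Z)-5-hydroxy-3-methylpent-3-enoic acid | OC/C=C(C)\CC(=O)O | intermediate
4 | 4-methyl-3,6-dihydro-2H-pyran-2-one | CC1=CCOC(=O)C1 | intermediate
5 | sodium (Z)-5-hydroxy-3-methylpent-3-enoate | [Na+].[O-]C(=O)C/C(C)=C\CO | intermediate
6 | tert-butyldimethylsilyl (Z)-5-[(tert-butyldimethylsilyl)oxy]-3-methylpent-3-enoate | CC(C)(C)[Si](C)(C)OC/C=C(C)\CC(=O)O[Si](C)(C)C(C)(C)C | intermediate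
7 | (Z)-5-[(tert-butyldimethylsilyl)oxy]-3-methylpent-3-enoic acid | CC(C)(C)[Si](C)(C)OC/C=C(C)\CC(=O)O | intermediate
8 | (S)-4-benzyl-1,3-oxazolidin-2-one | O=C1N[C@@H](Cc2ccccc2)CO1 | starting material
9 | mixed anhydride of acid 7 with pivalic acid | CC(C)(C)[Si](C)(C)OC/C=C(C)\CC(=O)OC(=O)C(C)(C)C | intermediate
10 | lithium salt of (S)-4-benzyl-1,3-oxazolidin-2-one | [Li]N1C(=O)OC[C@@H]1Cc1ccccc1 | intermediate
11 | (S)-4-benzyl-3-[(Z)-5-(tert-butyldimethylsilyloxy)-3-methylpent-3-enoyl]oxazolidin-2-one | CC(C)(C)[Si](C)(C)OC/C=C(C)\CC(=O)N1C(=O)OC[C@@H]1Cc1ccccc1 | intermediate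
12 | 3-[(4-methoxybenzyl)oxy]propanal | COc1ccc(COCCC=O)cc1 | starting material
13 | dibutylboron Z(O)-dienolate of imide 11 | CCCCB(CCCC)O/C(=C\C(C)=C/CO[Si](C)(C)C(C)(C)C)N1C(=O)OC[C@@H]1Cc1ccccc1 | intermediate
14 | (S)-4-benzyl-3-[(2S,3R)-3-hydroxy-5-(4-methoxybenzyloxy)-2-{(Z)-4-(tert-butyldimethylsilyloxy)but-2-en-2-yl}pentanoyl]oxazolidin-2-one | COc1ccc(COCC[C@@H](O)[C@H](/C(C)=C\CO[Si](C)(C)C(C)(C)C)C(=O)N2C(=O)OC[C@@H]2Cc2ccccc2)cc1 | intermediate
15 | (2S,3R)-3-hydroxy-N-methoxy-N-methyl-5-(4-methoxybenzyloxy)-2-[(Z)-4-(tert-butyldimethylsilyloxy)but-2-en-2-yl]pentanamide | COc1ccc(COCC[C@@H](O)[C@H](/C(C)=C\CO[Si](C)(C)C(C)(C)C)C(=O)N(C)OC)cc1 | intermediate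
16 | C6 TBS ether of Weinreb amide 15 (2S,3R) | COc1ccc(COCC[C@@H](O[Si](C)(C)C(C)(C)C)[C@H](/C(C)=C\CO[Si](C)(C)C(C)(C)C)C(=O)N(C)OC)cc1 | intermediate
17 | lithium alkoxide of the tetrahedral adduct of 16 with (methoxymethoxy)methyllithium | COc1ccc(COCC[C@@H](O[Si](C)(C)C(C)(C)C)[C@H](/C(C)=C\CO[Si](C)(C)C(C)(C)C)C(O[Li])(COCOC)N(C)OC)cc1 | intermediate
18 | (3S,4R)-4-(tert-butyldimethylsilyloxy)-1-(methoxymethoxy)-6-(4-methoxybenzyloxy)-3-[(Z)-4-(tert-butyldimethylsilyloxy)but-2-en-2-yl]hexan-2-one | COc1ccc(COCC[C@@H](O[Si](C)(C)C(C)(C)C)[C@H](/C(C)=C\CO[Si](C)(C)C(C)(C)C)C(=O)COCOC)cc1 | intermediate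
19 | methylidene analogue of ketone 18 (C4=C3H2), stereocentres unchanged | COc1ccc(COCC[C@@H](O[Si](C)(C)C(C)(C)C)[C@H](/C(C)=C\CO[Si](C)(C)C(C)(C)C)C(=C)COCOC)cc1 | intermediate
20 | primary alcohol from PMB cleavage of 19 (free C8 hydroxyl) | OCC[C@@H](O[Si](C)(C)C(C)(C)C)[C@H](/C(C)=C\CO[Si](C)(C)C(C)(C)C)C(=C)COCOC | intermediate
21 | C8 aldehyde from 20 | O=CC[C@@H](O[Si](C)(C)C(C)(C)C)[C@H](/C(C)=C\CO[Si](C)(C)C(C)(C)C)C(=C)COCOC | intermediate
22 | C8 carboxylic acid from 20 | OC(=O)C[C@@H](O[Si](C)(C)C(C)(C)C)[C@H](/C(C)=C\CO[Si](C)(C)C(C)(C)C)C(=C)COCOC | intermediate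
23 | seco acid (C8 acid, free C2 allylic hydroxyl, C6 TBS ether) | OC(=O)C[C@@H](O[Si](C)(C)C(C)(C)C)[C@H](/C(C)=C\CO)C(=C)COCOC | intermediate
24 | mixed anhydride of seco acid 23 with 2-methyl-6-nitrobenzoic acid | Cc1cccc([N+](=O)[O-])c1C(=O)OC(=O)C[C@@H](O[Si](C)(C)C(C)(C)C)[C@H](/C(C)=C\CO)C(=C)COCOC | intermediate
25 | (4R,5R,Z)-4-(tert-butyldimethylsilyloxy)-5-[3-(methoxymethoxy)prop-1-en-2-yl]-6-methyl-3,4,5,8-tetrahydro-2H-oxocin-2-one | O=C1C[C@@H](O[Si](C)(C)C(C)(C)C)[C@H](/C(C)=C\CO1)C(=C)COCOC | intermediate
26 | (4R,5R,Z)-4-(tert-butyldimethylsilyloxy)-5-[3-(methoxymethoxy)prop-1-en-2-yl]-6-methyl-2-methylidene-3,4,5,8-tetrahydro-2H-oxocine | C=C1C[C@@H](O[Si](C)(C)C(C)(C)C)[C@H](/C(C)=C\CO1)C(=C)COCOC | intermediate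
27 | (3S,4R,5R)-5-(tert-butyldimethylsilyloxy)-3-ethenyl-4-[3-(methoxymethoxy)prop-1-en-2-yl]-3-methylcyclohexan-1-one | C=C[C@]1(C)CC(=O)C[C@@H](O[Si](C)(C)C(C)(C)C)[C@H]1C(=C)COCOC | intermediate
28 | lithium enolate (C7=C8) of ketone 27 | C=C[C@]1(C)CC(O[Li])=C[C@@H](O[Si](C)(C)C(C)(C)C)[C@H]1C(=C)COCOC | intermediate
29 | enol triflate (C7=C8–OTf) of ketone 27 | C=C[C@]1(C)CC(OS(=O)(=O)C(F)(F)F)=C[C@@H](O[Si](C)(C)C(C)(C)C)[C@H]1C(=C)COCOC | intermediate
30 | cyclohexene (C7=C8) with C6 TBS ether, ring stereocentres as in 27 | C=C[C@]1(C)CC=C[C@@H](O[Si](C)(C)C(C)(C)C)[C@H]1C(=C)COCOC | intermediate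
31 | allylic alcohol (free C6 hydroxyl) from 30 | C=C[C@]1(C)CC=C[C@@H](O)[C@H]1C(=C)COCOC | intermediate
32 | 2-bromo-1-ethoxyethyl ether of 31 (acetal epimers) | C=C[C@]1(C)CC=C[C@@H](OC(CBr)OCC)[C@H]1C(=C)COCOC | intermediate
33 | cis-fused bicyclic ethyl acetal with C8 α-hydroperoxide | C=C[C@]1(C)C[C@H](OO)[C@H]2CC(OCC)O[C@H]2[C@H]1C(=C)COCOC | intermediate
34 | cis-fused bicyclic ethyl acetal with C8 α-hydroxyl (C6 O and C7 C11 on the β face) | C=C[C@]1(C)C[C@H](O)[C@H]2CC(OCC)O[C@H]2[C@H]1C(=C)COCOC | intermediate
35 | methyl (S)-3-hydroxy-2-methylpropanoate (Roche ester) | COC(=O)[C@@H](C)CO | starting material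
36 | methyl (S)-3-(methoxymethoxy)-2-methylpropanoate | COC(=O)[C@@H](C)COCOC | intermediate
37 | (S)-3-(methoxymethoxy)-2-methylpropanoic acid | OC(=O)[C@@H](C)COCOC | intermediate
38 | mixed anhydride of acid 37 with 2,4,6-trichlorobenzoic acid | O=C(OC(=O)[C@@H](C)COCOC)c1c(Cl)cc(Cl)cc1Cl | intermediate
39 | C8 (S)-3-(methoxymethoxy)-2-methylpropanoate of alcohol 34 | C=C[C@]1(C)C[C@H](OC(=O)[C@@H](C)COCOC)[C@H]2CC(OCC)O[C@H]2[C@H]1C(=C)COCOC | intermediate
40 | 2-bromotetrahydrofuran bis(dimethylborinate) formed from 39 | C=C[C@]1(C)C[C@H](OC(=O)[C@@H](C)COB(C)C)[C@H]2CC(Br)O[C@H]2[C@H]1C(=C)COB(C)C | intermediate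
41 | lactol with free C15 and side-chain hydroxyls (lactol epimers) | C=C[C@]1(C)C[C@H](OC(=O)[C@@H](C)CO)[C@H]2CC(O)O[C@H]2[C@H]1C(=C)CO | intermediate
42 | α-methylidene lactol (lactol epimers) | C=C[C@]1(C)C[C@H](OC(=O)[C@@H](C)CO)[C@H]2C(=C)C(O)O[C@H]2[C@H]1C(=C)CO | intermediate
43 | 2-[(1S,2S,3R,4S,6S)-4-ethenyl-2-hydroxy-6-{[(2S)-3-hydroxy-2-methylpropanoyl]oxy}-3-(3-hydroxyprop-1-en-2-yl)-4-methylcyclohexyl]prop-2-enoic acid (CNP0462645.1) | C=C[C@]1(C)C[C@H](OC(=O)[C@@H](C)CO)[C@@H](C(=C)C(=O)O)[C@@H](O)[C@H]1C(=C)CO | target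

**Step count and risks**
Total step count: 25. Longest linear sequence: 23 steps (steps 1–19 and 22–25); steps 20–21 make the side-chain acid.

Steps most likely to fail:

Step 14. The constrained bicyclic transition state may demand a temperature at which facial selectivity erodes or the enol ether ionises and decomposes. The fallback leaves from 26 and replaces the thermal pericyclic reaction with an organoaluminium-promoted, charge-accelerated rearrangement. Triisobutylaluminium in toluene at −78 °C to rt should bind the ring oxygen, trigger the same C9–C10 bond formation under mild conditions and reduce the aluminium-bound carbonyl in situ by β-hydride transfer. This would give the C8 carbinol, cyclohexanol F1 (C8 epimers), and Dess–Martin oxidation of F1 would return to ketone 27.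

Step 19. Hydrogen transfer to the radical before ring closure, or oxygen capture before cyclisation, may compete with the desired cyclisation–oxygenation. The fallback leaves from 27 and closes the same ring by ionic chemistry. HF·pyridine should give the β-hydroxy ketone F2, and ethyl vinyl ether/NBS the bromoacetal ketone F3. KOt-Bu in THF at 0 °C should then effect intramolecular enolate alkylation (5-exo-tet) at C7 to the cis-fused keto acetal F4. L-Selectride at −78 °C should attack C8 from the open α face to give the axial β-alcohol F5. Mitsunobu esterification of F5 with acid 37 (PPh3, DIAD, toluene) should invert C8 and rejoin the route at ester 39.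

Step 25. The lactol may oxidise sluggishly, or the product hydroxy acid may close to the γ-lactone in the acidic buffer. The fallback leaves from 42 and oxidises the lactol deliberately with MnO2 in CH2Cl2 to the α-methylidene-γ-lactone F6. Controlled saponification (LiOH, 1.1 equiv, THF/H2O, 0 °C) should then open the strained cis-fused lactone faster than the α-branched secondary C8 ester. Neutralisation to pH 5 in the cold would deliver 43.

**Further compounds**
F1 | step 14 | C8 carbinol of ketone 27 (C8 epimers), 5-(tert-butyldimethylsilyloxy)-3-ethenyl-4-[3-(methoxymethoxy)prop-1-en-2-yl]-3-methylcyclohexan-1-ol | C=C[C@]1(C)CC(O)C[C@@H](O[Si](C)(C)C(C)(C)C)[C@H]1C(=C)COCOC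
F2 | step 19 | β-hydroxy ketone (desilylated 27) | C=C[C@]1(C)CC(=O)C[C@@H](O)[C@H]1C(=C)COCOC
F3 | step 19 | 2-bromo-1-ethoxyethyl ether of F2 (acetal epimers) | C=C[C@]1(C)CC(=O)C[C@@H](OC(CBr)OCC)[C@H]1C(=C)COCOC
F4 | step 19 | cis-fused bicyclic ethyl acetal with C8 ketone | C=C[C@]1(C)CC(=O)[C@H]2CC(OCC)O[C@H]2[C@H]1C(=C)COCOC
F5 | step 19 | cis-fused bicyclic ethyl acetal with C8 β-hydroxyl (C8 epimer of 34) | C=C[C@]1(C)C[C@@H](O)[C@H]2CC(OCC)O[C@H]2[C@H]1C(=C)COCOC
F6 | step 25 | cis-fused α-methylidene-γ-lactone (6,12-olide) bearing the C8 ester and free C15 hydroxyl | C=C[C@]1(C)C[C@H](OC(=O)[C@@H](C)CO)[C@H]2C(=C)C(=O)O[C@H]2[C@H]1C(=C)CO
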